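**Strategy**

Ring A is built around the side chain instead of being alkylated. C8 lies between two oxygen-bearing carbons, C7 and C8a, which is the 2-alkylresorcinol pattern that a vinylketene delivers to an ynol ether. Heating a limonene-derived siloxyalkyne, which already holds C1″–C5″, the isopropenyl group and the (2″R) centre, with 3-(triisopropylsilyloxy)cyclobutenone should forge C8–C8a, C6–C7 and C4a–C8a and close ring A in one operation. C8a–OH is left free and the C5 and C7 oxygens silylated, so a 6-alkyl isomer cannot arise. Ortho-formylation, chromone closure, catalytic asymmetric C2 arylation and a single fluoride deprotection complete the flavanone.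

Key step: step 7

**Remarks and assumptions**

- Target read from the SMILES: (2S) at the flavanone carbon, (2″R) in the side chain; flavanone numbering is used throughout.
- Design choice: every phenolic oxygen is carried as a silyl ether, with the C5 oxygen coming from a 3-silyloxycyclobutenone. No alkyl ether then has to be cleaved with a Lewis acid next to two acid-labile 1,1-disubstituted alkenes and a C7 oxygen that could close a chroman onto the isopropenyl group. For the same reason the acetyl group is introduced without Friedel–Crafts or Fries conditions.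
- Assumption: (+)-limonene 1,2-oxide (cis/trans mixture, 4R, made from (R)-limonene) and cyclobutane-1,3-dione are purchased.
- Assumption: (R)-t-BuPyOx is the ligand enantiomer expected to give 2S, by analogy with the facial preference of this catalyst type on cyclic enones; the sense must be confirmed on the first sample, and the antipodal ligand is equally available.

**Route**

Step 1
Reactants: 1 (4R)-limonene 1,2-oxide (cis/trans mixture)
Product: 3 (3R)-6-oxo-3-(prop-1-en-2-yl)heptanal, via limonene-1,2-diol 2 (not isolated)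
Conditions: H5IO6, THF/H2O, 0 °C → rt
Reagents that add atoms: water, O
Why: Acid-promoted epoxide hydrolysis followed by Malaprade glycol cleavage should open the ring between C1 and C2 of either epoxide isomer, while the isopropenyl group and the C4 stereocentre (which becomes C2″) are not involved.

Step 2
Reactants: 3 (3R)-6-oxo-3-(prop-1-en-2-yl)heptanal
Product: 4 (3R)-6-oxo-3-(prop-1-en-2-yl)heptanoic acid
Conditions: NaClO2, NaH2PO4, 2-methyl-2-butene (excess), t-BuOH/H2O, 0 °C → rt
Reagents that add atoms: sodium chlorite, [Na+].[O-]Cl=O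
Why: Pinnick oxidation is selective for the aldehyde over the methyl ketone, the scavenger removes hypochlorous acid before it can attack the isopropenyl group, and the stereocentre is β to the carbonyl and cannot epimerise.

Step 3
Reactants: 4 (3R)-6-oxo-3-(prop-1-en-2-yl)heptanoic acid
Product: 5 methyl (3R)-6-oxo-3-(prop-1-en-2-yl)heptanoate
Conditions: MeI, K2CO3, DMF, rt
Reagents that add atoms: iodomethane, CI
Why: SN2 O-alkylation of the carboxylate gives the ester without any acid, so the alkene is untouched.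

Step 4
Reactants: 5 methyl (3R)-6-oxo-3-(prop-1-en-2-yl)heptanoate
Product: 6 methyl (3R)-6-methyl-3-(prop-1-en-2-yl)hept-6-enoate
Conditions: Ph3PCH3Br, KOt-Bu, THF, 0 °C → rt
Reagents that add atoms: methyltriphenylphosphonium bromide, C[P+](c1ccccc1)(c1ccccc1)c1ccccc1.[Br-]
Why: Wittig methylenation with the unstabilised ylide should take the ketone far faster than the ester and installs the C5″ methylidene.

Step 5
Reactants: 6 methyl (3R)-6-methyl-3-(prop-1-en-2-yl)hept-6-enoate
Product: 9 triisopropyl{[(4R)-7-methyl-4-(prop-1-en-2-yl)oct-7-en-1-yn-1-yl]oxy}silane, via dibromoketone lithium enolate 7 (not isolated), via lithium ynolate 8 (not isolated)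
Conditions: CH2Br2, LiTMP, THF, –78 °C; LiHMDS; n-BuLi, –78 → 25 °C; TIPSCl, –78 → 25 °C
Reagents that add atoms: dibromomethane, BrCBr; chlorotriisopropylsilane, CC(C)[Si](Cl)(C(C)C)C(C)C
Why: Kowalski ynolate formation (addition of LiCHBr2, enolisation, Br/Li exchange and 1,2-shift of the alkyl group to the carbenoid carbon) followed by O-silylation with the bulky silyl chloride should give the TIPS ynol ether, the migrating carbon being the C1″ methylene so that the stereocentre is untouched.

Step 6
Reactants: 10 cyclobutane-1,3-dione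
Product: 11 3-(triisopropylsilyloxy)cyclobut-2-en-1-one
Conditions: TIPSOTf, Et3N, CH2Cl2, –78 → 0 °C
Reagents that add atoms: triisopropylsilyl triflate, CC(C)[Si](OS(=O)(=O)C(F)(F)F)(C(C)C)C(C)C
Why: O-silylation of the enolate of an acidic 1,3-dione gives the vinylogous silyl ester, and the symmetry of the dione allows only one product.

Step 7
Reactants: 9 triisopropyl{[(4R)-7-methyl-4-(prop-1-en-2-yl)oct-7-en-1-yn-1-yl]oxy}silane; 11 3-(triisopropylsilyloxy)cyclobut-2-en-1-one
Product: 16 2-[(2R)-5-methyl-2-(prop-1-en-2-yl)hex-5-en-1-yl]-3,5-bis(triisopropylsilyloxy)phenol, via silyloxy vinylketene 12 (not isolated), via vinylcyclobutenone 13 (not isolated), via dienylketene 14 (not isolated), via cyclohexadienone 15 (not isolated)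
Conditions: 9 (1.2 equiv), PhMe (degassed), sealed tube, 80 → 110 °C
Reagents that add atoms: none
Why: Cyclobutenone 11 should open thermally (4π, conrotatory) to vinylketene 12, whose electrophilic carbonyl carbon is attacked by the nucleophilic, alkyl-bearing carbon of ynol ether 9 in a regioselective [2+2] cycloaddition to give 13, and a second 4π opening releases dienylketene 14. Ring A then closes by a thermally allowed disrotatory 6π electrocyclisation that forms C4a–C8a, and cyclohexadienone 15 tautomerises to phenol 16, so C8–C8a, C6–C7 and C4a–C8a are all made in one flask. The closest known reaction type is the Danheiser benzannulation of a cyclobutenone with a siloxyalkyne, applied here to a vinylogous-ester cyclobutenone. No stereocentre is created (the sp3 ring carbon of 13 is lost on ring opening), and C2″ is insulated from the reacting alkyne by the C1″ methylene, so it cannot epimerise. The one selectivity needed is the orientation of the [2+2], which the oxygen-polarised triple bond of 9 fixes: the ketene oxygen becomes C8a–OH, the alkyne oxygen C7–OTIPS and the cyclobutenone oxygen C5–OTIPS, with the chain locked at C8. The slight excess of 9 should limit O-acylation of 16 by 12, and the temperature is kept below that at which siloxyalkynes rearrange to silylketenes.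

Step 8
Reactants: 16 2-[(2R)-5-methyl-2-(prop-1-en-2-yl)hex-5-en-1-yl]-3,5-bis(triisopropylsilyloxy)phenol
Product: 17 2-hydroxy-3-[(2R)-5-methyl-2-(prop-1-en-2-yl)hex-5-en-1-yl]-4,6-bis(triisopropylsilyloxy)benzaldehyde
Conditions: MgCl2 (anhydrous), Et3N, (CH2O)n, THF, 65 °C; aq. citric acid work-up
Reagents that add atoms: paraformaldehyde (as formaldehyde), C=O
Why: Casnati–Skattebøl formylation delivers formaldehyde through the magnesium phenoxide to an ortho position only, and the single free ortho carbon is the future C4a; the medium is basic, so the alkenes and silyl ethers should survive.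

Step 9
Reactants: 17 2-hydroxy-3-[(2R)-5-methyl-2-(prop-1-en-2-yl)hex-5-en-1-yl]-4,6-bis(triisopropylsilyloxy)benzaldehyde
Product: 18 2-(1-hydroxyethyl)-6-[(2R)-5-methyl-2-(prop-1-en-2-yl)hex-5-en-1-yl]-3,5-bis(triisopropylsilyloxy)phenol (both carbinol epimers)
Conditions: MeMgBr (3 equiv), THF, –78 → 0 °C; pH 7 aqueous quench; used crude
Reagents that add atoms: methylmagnesium bromide, C[Mg]Br
Why: Grignard addition to the salicylaldehyde (first equivalent consumed by the phenol) gives the benzylic alcohol, whose new carbinol centre is removed in the next step and is therefore left uncontrolled.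

Step 10
Reactants: 18 2-(1-hydroxyethyl)-6-[(2R)-5-methyl-2-(prop-1-en-2-yl)hex-5-en-1-yl]-3,5-bis(triisopropylsilyloxy)phenol
Product: 19 1-{2-hydroxy-3-[(2R)-5-methyl-2-(prop-1-en-2-yl)hex-5-en-1-yl]-4,6-bis(triisopropylsilyloxy)phenyl}ethan-1-one
Conditions: MnO2 (activated, excess), CH2Cl2, rt
Reagents that add atoms: none
Why: Manganese dioxide oxidation is selective for the benzylic alcohol and should leave the phenol, the alkenes and the silyl ethers alone, giving the hydrogen-bonded ortho-hydroxyacetophenone under neutral conditions.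

Step 11
Reactants: 19 1-{2-hydroxy-3-[(2R)-5-methyl-2-(prop-1-en-2-yl)hex-5-en-1-yl]-4,6-bis(triisopropylsilyloxy)phenyl}ethan-1-one
Product: 21 8-[(2R)-5-methyl-2-(prop-1-en-2-yl)hex-5-en-1-yl]-5,7-bis(triisopropylsilyloxy)-4H-chromen-4-one, via enaminone 20 (not isolated)
Conditions: Me2NCH(OMe)2, PhMe, 90 °C; concentrate; AcOH, CH2Cl2, 40 °C
Reagents that add atoms: N,N-dimethylformamide dimethyl acetal, COC(OC)N(C)C
Why: Enaminone formation at the methyl ketone followed by weak-acid-promoted intramolecular addition–elimination of the C8a hydroxyl (loss of dimethylamine) is the standard chromone closure, and acetic acid is too weak to protonate the 1,1-disubstituted alkenes.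

Step 12
Reactants: 21 8-[(2R)-5-methyl-2-(prop-1-en-2-yl)hex-5-en-1-yl]-5,7-bis(triisopropylsilyloxy)-4H-chromen-4-one; 22 [4-(tert-butyldimethylsilyloxy)phenyl]boronic acid
Product: 23 (2S)-2-[4-(tert-butyldimethylsilyloxy)phenyl]-8-[(2R)-5-methyl-2-(prop-1-en-2-yl)hex-5-en-1-yl]-5,7-bis(triisopropylsilyloxy)-2,3-dihydro-4H-chromen-4-one
Conditions: Pd(OCOCF3)2 (10 mol %), (R)-t-BuPyOx (12 mol %), NH4PF6 (30 mol %), H2O (5 equiv), 22 (2.5 equiv), ClCH2CH2Cl, 60 °C
Reagents that add atoms: none
Why: Pd(II)/pyridine-oxazoline-catalysed asymmetric conjugate addition of an arylboronic acid to a chromone (transmetalation, enantio-determining insertion of C2=C3 into the aryl–Pd bond, protonolysis of the Pd enolate by water) sets C2, with the tert-butyl group of the ligand selecting the enone face and the remote C2″ centre expected to have no say; the non-basic medium should prevent ring opening of the flavanone.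

Step 13
Reactants: 23 (2S)-2-[4-(tert-butyldimethylsilyloxy)phenyl]-8-[(2R)-5-methyl-2-(prop-1-en-2-yl)hex-5-en-1-yl]-5,7-bis(triisopropylsilyloxy)-2,3-dihydro-4H-chromen-4-one
Product: 24 remangiflavanone A, (2S)-5,7-dihydroxy-2-(4-hydroxyphenyl)-8-[(2R)-5-methyl-2-(prop-1-en-2-yl)hex-5-en-1-yl]-2,3-dihydro-4H-chromen-4-one
Conditions: TBAF/AcOH (1:1, 4 equiv), THF, 0 °C
Reagents that add atoms: none
Why: Fluoride cleaves all three aryl silyl ethers, and the acetic acid buffer keeps the liberated phenols protonated so that phenoxide-driven retro-oxa-Michael opening, and with it epimerisation at C2, should not occur.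

**Compound list**

1 | (4R)-limonene 1,2-oxide, (4R)-1-methyl-4-(prop-1-en-2-yl)-7-oxabicyclo[4.1.0]heptane, cis/trans mixture | CC12OC1C[C@@H](CC2)C(C)=C | starting material
2 | (4R)-1-methyl-4-(prop-1-en-2-yl)cyclohexane-1,2-diol (not isolated) | CC1(O)C(O)C[C@@H](CC1)C(C)=C | intermediate
3 | (3R)-6-oxo-3-(prop-1-en-2-yl)heptanal | CC(=O)CC[C@H](CC=O)C(C)=C | intermediate
4 | (3R)-6-oxo-3-(prop-1-en-2-yl)heptanoic acid | CC(=O)CC[C@H](CC(=O)O)C(C)=C | intermediate
5 | methyl (3R)-6-oxo-3-(prop-1-en-2-yl)heptanoate | CC(=O)CC[C@H](CC(=O)OC)C(C)=C | intermediate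
6 | methyl (3R)-6-methyl-3-(prop-1-en-2-yl)hept-6-enoate | C=C(C)CC[C@H](CC(=O)OC)C(C)=C | intermediate
7 | lithium (4R)-1,1-dibromo-7-methyl-4-(prop-1-en-2-yl)octa-1,7-dien-2-olate (not isolated) | C=C(C)CC[C@H](CC([O-])=C(Br)Br)C(C)=C.[Li+] | intermediate
8 | lithium (4R)-7-methyl-4-(prop-1-en-2-yl)oct-7-en-1-yn-1-olate (not isolated) | C=C(C)CC[C@H](CC#C[O-])C(C)=C.[Li+] | intermediate
9 | triisopropyl{[(4R)-7-methyl-4-(prop-1-en-2-yl)oct-7-en-1-yn-1-yl]oxy}silane | C=C(C)CC[C@H](CC#CO[Si](C(C)C)(C(C)C)C(C)C)C(C)=C | intermediate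
10 | cyclobutane-1,3-dione | O=C1CC(=O)C1 | starting material
11 | 3-(triisopropylsilyloxy)cyclobut-2-en-1-one | O=C1C=C(O[Si](C(C)C)(C(C)C)C(C)C)C1 | intermediate
12 | 3-(triisopropylsilyloxy)buta-1,3-dien-1-one (not isolated) | C=C(O[Si](C(C)C)(C(C)C)C(C)C)C=C=O | intermediate
13 | 2-[(2R)-5-methyl-2-(prop-1-en-2-yl)hex-5-en-1-yl]-3-(triisopropylsilyloxy)-4-[1-(triisopropylsilyloxy)ethenyl]cyclobut-2-en-1-one, C4 epimers (not isolated) | C=C(C)CC[C@H](CC1=C(O[Si](C(C)C)(C(C)C)C(C)C)C(C(=C)O[Si](C(C)C)(C(C)C)C(C)C)C1=O)C(C)=C | intermediate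
14 | (3E)-2-[(2R)-5-methyl-2-(prop-1-en-2-yl)hex-5-en-1-yl]-3,5-bis(triisopropylsilyloxy)hexa-1,3,5-trien-1-one (not isolated) | C=C(C)CC[C@H](CC(=C=O)/C(O[Si](C(C)C)(C(C)C)C(C)C)=C\C(=C)O[Si](C(C)C)(C(C)C)C(C)C)C(C)=C | intermediate
15 | 2-[(2R)-5-methyl-2-(prop-1-en-2-yl)hex-5-en-1-yl]-3,5-bis(triisopropylsilyloxy)cyclohexa-2,4-dien-1-one (not isolated) | C=C(C)CC[C@H](CC1=C(O[Si](C(C)C)(C(C)C)C(C)C)C=C(O[Si](C(C)C)(C(C)C)C(C)C)CC1=O)C(C)=C | intermediate
16 | 2-[(2R)-5-methyl-2-(prop-1-en-2-yl)hex-5-en-1-yl]-3,5-bis(triisopropylsilyloxy)phenol | C=C(C)CC[C@H](Cc1c(O)cc(O[Si](C(C)C)(C(C)C)C(C)C)cc1O[Si](C(C)C)(C(C)C)C(C)C)C(C)=C | intermediate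
17 | 2-hydroxy-3-[(2R)-5-methyl-2-(prop-1-en-2-yl)hex-5-en-1-yl]-4,6-bis(triisopropylsilyloxy)benzaldehyde | C=C(C)CC[C@H](Cc1c(O)c(C=O)c(O[Si](C(C)C)(C(C)C)C(C)C)cc1O[Si](C(C)C)(C(C)C)C(C)C)C(C)=C | intermediate
18 | 2-(1-hydroxyethyl)-6-[(2R)-5-methyl-2-(prop-1-en-2-yl)hex-5-en-1-yl]-3,5-bis(triisopropylsilyloxy)phenol, both carbinol epimers | C=C(C)CC[C@H](Cc1c(O)c(C(C)O)c(O[Si](C(C)C)(C(C)C)C(C)C)cc1O[Si](C(C)C)(C(C)C)C(C)C)C(C)=C | intermediate
19 | 1-{2-hydroxy-3-[(2R)-5-methyl-2-(prop-1-en-2-yl)hex-5-en-1-yl]-4,6-bis(triisopropylsilyloxy)phenyl}ethan-1-one | C=C(C)CC[C@H](Cc1c(O)c(C(C)=O)c(O[Si](C(C)C)(C(C)C)C(C)C)cc1O[Si](C(C)C)(C(C)C)C(C)C)C(C)=C | intermediate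
20 | (2E)-3-(dimethylamino)-1-{2-hydroxy-3-[(2R)-5-methyl-2-(prop-1-en-2-yl)hex-5-en-1-yl]-4,6-bis(triisopropylsilyloxy)phenyl}prop-2-en-1-one (not isolated) | C=C(C)CC[C@H](Cc1c(O)c(C(=O)/C=C/N(C)C)c(O[Si](C(C)C)(C(C)C)C(C)C)cc1O[Si](C(C)C)(C(C)C)C(C)C)C(C)=C | intermediate
21 | 8-[(2R)-5-methyl-2-(prop-1-en-2-yl)hex-5-en-1-yl]-5,7-bis(triisopropylsilyloxy)-4H-chromen-4-one | C=C(C)CC[C@H](Cc1c(O[Si](C(C)C)(C(C)C)C(C)C)cc(O[Si](C(C)C)(C(C)C)C(C)C)c2c1OC=CC2=O)C(C)=C | intermediate
22 | [4-(tert-butyldimethylsilyloxy)phenyl]boronic acid | CC(C)(C)[Si](C)(C)Oc1ccc(B(O)O)cc1 | starting material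
23 | (2S)-2-[4-(tert-butyldimethylsilyloxy)phenyl]-8-[(2R)-5-methyl-2-(prop-1-en-2-yl)hex-5-en-1-yl]-5,7-bis(triisopropylsilyloxy)-2,3-dihydro-4H-chromen-4-one | C=C(C)CC[C@H](Cc1c(O[Si](C(C)C)(C(C)C)C(C)C)cc(O[Si](C(C)C)(C(C)C)C(C)C)c2c1O[C@H](c1ccc(O[Si](C)(C)C(C)(C)C)cc1)CC2=O)C(C)=C | intermediate
24 | remangiflavanone A, (2S)-5,7-dihydroxy-2-(4-hydroxyphenyl)-8-[(2R)-5-methyl-2-(prop-1-en-2-yl)hex-5-en-1-yl]-2,3-dihydro-4H-chromen-4-one | C=C(C)CC[C@H](Cc1c(O)cc(O)c2c1O[C@H](c1ccc(O)cc1)CC2=O)C(=C)C | target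

**Step count**

Total: 13 steps. Longest linear sequence: 12 steps (1 → 24 through steps 1–5 and 7–13); step 6 is a one-step side branch.

**Steps most likely to fail, with fallbacks**

Step 7 (benzannulation). The donor-substituted cyclobutenone may resist thermal ring opening until temperatures at which the siloxyalkyne is lost to silylketene rearrangement or oligomerisation, and the phenol may be O-acylated by unconsumed vinylketene. The fallback produces the same vinylketene 12 at room temperature by a photochemical Wolff rearrangement instead of a cyclobutenone opening. It sets out from siloxyalkyne 9 and returns at phenol 16. Commercial butane-2,3-dione is mono-silylated (TIPSOTf, Et3N) to 3-(triisopropylsilyloxy)but-3-en-2-one F1. Kinetic enolisation and trifluoroacetylation (LiHMDS, CF3CO2CH2CF3, –78 °C) give 1,1,1-trifluoro-5-(triisopropylsilyloxy)hex-5-ene-2,4-dione F2. Detrifluoroacetylative diazo transfer (MsN3, Et3N, MeCN/H2O) gives 1-diazo-3-(triisopropylsilyloxy)but-3-en-2-one F3. Irradiation of F3 with 9 in CH2Cl2 at rt should generate 12 in the presence of the ynol ether, and brief warming to 80 °C should finish the cascade to 16.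

Step 12 (asymmetric arylation). The electron-rich chromone with its peri silyloxy group may turn over slowly, the aryl–palladium species may instead insert into or isomerise the 1,1-disubstituted alkenes, or facial selectivity may be insufficient. The fallback forms the C2–O1 bond instead of the C2–aryl bond. It sets out from acetophenone 19 and returns at flavanone 23. Pyrrolidine-mediated aldol condensation of 19 with commercial 4-(tert-butyldimethylsilyloxy)benzaldehyde (EtOH, 50 °C) should give the chalcone (2E)-3-[4-(tert-butyldimethylsilyloxy)phenyl]-1-{2-hydroxy-3-[(2R)-5-methyl-2-(prop-1-en-2-yl)hex-5-en-1-yl]-4,6-bis(triisopropylsilyloxy)phenyl}prop-2-en-1-one F4. Under the same amine conditions F4 should close by oxa-Michael addition to 23 and its C2 epimer, the (2R)-configured flavanone F5. Because C2″ is fixed, these are diastereomers and can be separated by preparative HPLC. F5 can be re-equilibrated through F4 and recycled.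

Step 5 (ynolate formation and silylation). The carbenoid rearrangement may be incomplete, the ynolate may be silylated on carbon or protonated, and excess alkyllithium may metalate the allylic positions on warming. The fallback reaches the ynolate by oxidation of an acetylide instead of ester homologation. It sets out from ester 6 and returns at ynolate 8, and from there at 9. DIBAL-H (CH2Cl2, –78 °C) reduces 6 to (3R)-6-methyl-3-(prop-1-en-2-yl)hept-6-enal F6. Ohira–Bestmann alkynylation (dimethyl (1-diazo-2-oxopropyl)phosphonate, K2CO3, MeOH) gives (4R)-7-methyl-4-(prop-1-en-2-yl)oct-7-en-1-yne F7. n-BuLi (THF, –78 °C) gives lithium (4R)-7-methyl-4-(prop-1-en-2-yl)oct-7-en-1-yn-1-ide F8. Lithium tert-butyl peroxide (t-BuOOH, LiHMDS, –78 → 0 °C) should oxidise F8 to ynolate 8, which TIPSOTf converts to 9.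

**Further compounds**

F1 | step 7 | 3-(triisopropylsilyloxy)but-3-en-2-one | CC(=O)C(=C)O[Si](C(C)C)(C(C)C)C(C)C
F2 | step 7 | 1,1,1-trifluoro-5-(triisopropylsilyloxy)hex-5-ene-2,4-dione | C=C(O[Si](C(C)C)(C(C)C)C(C)C)C(=O)CC(=O)C(F)(F)F
F3 | step 7 | 1-diazo-3-(triisopropylsilyloxy)but-3-en-2-one | C=C(O[Si](C(C)C)(C(C)C)C(C)C)C(=O)C=[N+]=[N-]
F4 | step 12 | (2E)-3-[4-(tert-butyldimethylsilyloxy)phenyl]-1-{2-hydroxy-3-[(2R)-5-methyl-2-(prop-1-en-2-yl)hex-5-en-1-yl]-4,6-bis(triisopropylsilyloxy)phenyl}prop-2-en-1-one | C=C(C)CC[C@H](Cc1c(O)c(C(=O)/C=C/c2ccc(O[Si](C)(C)C(C)(C)C)cc2)c(O[Si](C(C)C)(C(C)C)C(C)C)cc1O[Si](C(C)C)(C(C)C)C(C)C)C(C)=C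
F5 | step 12 | (2R)-2-[4-(tert-butyldimethylsilyloxy)phenyl]-8-[(2R)-5-methyl-2-(prop-1-en-2-yl)hex-5-en-1-yl]-5,7-bis(triisopropylsilyloxy)-2,3-dihydro-4H-chromen-4-one | C=C(C)CC[C@H](Cc1c(O[Si](C(C)C)(C(C)C)C(C)C)cc(O[Si](C(C)C)(C(C)C)C(C)C)c2c1O[C@@H](c1ccc(O[Si](C)(C)C(C)(C)C)cc1)CC2=O)C(C)=C
F6 | step 5 | (3R)-6-methyl-3-(prop-1-en-2-yl)hept-6-enal | C=C(C)CC[C@H](CC=O)C(C)=C
F7 | step 5 | (4R)-7-methyl-4-(prop-1-en-2-yl)oct-7-en-1-yne | C=C(C)CC[C@H](CC#C)C(C)=C
F8 | step 5 | lithium (4R)-7-methyl-4-(prop-1-en-2-yl)oct-7-en-1-yn-1-ide | C=C(C)CC[C@H](CC#C[Li])C(C)=C
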